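Everything rests on cutting the C2–C1' bond between pyranone ring C and ring B of the chromene unit. The key step exploits the vinylogous-ester polarisation O1–C2=C3–C4=O of ring C, which makes C2 the acceptor carbon for an aryl–palladium species. Its precursor is neither flavone nor chromone but saturated 7-acetoxy-6-prenylchroman-4-one, with no activating group at C2, paired with a 2,2-dimethylchromen-6-yl pinacol boronate. In one flask aerobic divalent-palladium catalysis dehydrogenates C2–C3, arylates the new C2–H bond by an oxidative boron-Heck reaction and restores the enone. Methanolysis of the acetate in the same pot releases kanzonol E. Each fragment takes two steps.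

Key step: step 5

Remark: flavone numbering is used (ring C = O1, C2, C3, C4; ring A = C5 to C8; ring B primed). The target has no stereocentre and its ring alkene is geometrically fixed, so only regiochemistry and chemoselectivity need control.

Step 1
Reactants: 1 7-hydroxychroman-4-one; 2 2-methylbut-3-en-2-ol
Product: 3 7-hydroxy-6-(3-methylbut-2-en-1-yl)chroman-4-one
Conditions: BF3·OEt2 (30 mol %), dioxane, rt, slow addition of 2
Reagents that add atoms: none
Why: Friedel–Crafts allylation, in which BF3 ionises the tertiary allylic alcohol to the prenyl cation and its primary terminus should be taken by C6 of ring A, the position ortho to the 7-OH and para to O1 that is less crowded than C8 between the two oxygens.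

Step 2
Reactants: 3 7-hydroxy-6-(3-methylbut-2-en-1-yl)chroman-4-one
Product: 4 6-(3-methylbut-2-en-1-yl)-4-oxochroman-7-yl acetate
Conditions: Ac2O, pyridine, 0 °C to rt
Reagents that add atoms: acetic anhydride, CC(=O)OC(C)=O
Why: Standard O-acetylation of the only hydroxyl group, giving an ester that masks the phenol against palladium-mediated oxidative cyclisation onto the prenyl alkene in step 5 and can later be removed without acid.

Step 3
Reactants: 5 4-bromophenol; 6 3-methylbut-2-enal
Product: 8 6-bromo-2,2-dimethyl-2H-chromene, via o-quinone methide 7 (not isolated)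
Conditions: PhB(OH)2 (1 equiv), AcOH, toluene, reflux, Dean–Stark
Reagents that add atoms: none
Why: Boronic-acid-templated ortho-hydroxyalkylation of the phenol by the enal, followed by thermal loss of PhB(OH)2, should give o-quinone methide 7, whose oxa-6π electrocyclisation closes the 2,2-dimethylpyran ring, the para bromine leaving only two equivalent ortho positions open.

Step 4
Reactants: 8 6-bromo-2,2-dimethyl-2H-chromene
Product: 9 2-(2,2-dimethyl-2H-chromen-6-yl)-4,4,5,5-tetramethyl-1,3,2-dioxaborolane
Conditions: B2pin2, PdCl2(dppf) (3 mol %), KOAc (3 equiv), dioxane, 85 °C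
Reagents that add atoms: bis(pinacolato)diboron, CC1(C)OB(B2OC(C)(C)C(C)(C)O2)OC1(C)C
Why: Miyaura borylation (oxidative addition of zerovalent palladium into the aryl C–Br bond, acetate-assisted transmetalation from B2pin2, reductive elimination), which should leave the hindered chromene alkene untouched.

Step 5
Reactants: 4 6-(3-methylbut-2-en-1-yl)-4-oxochroman-7-yl acetate; 9 2-(2,2-dimethyl-2H-chromen-6-yl)-4,4,5,5-tetramethyl-1,3,2-dioxaborolane (2 equiv)
Product: 12 kanzonol E, via chromone acetate 10 (not isolated), via kanzonol E acetate 11 (not isolated)
Conditions: Pd(OCOCF3)2 (10 mol %), 5-nitro-1,10-phenanthroline (20 mol %), O2 (1 atm), DMSO, 100 °C; then N2 purge, rt, MeOH, K2CO3 (3 equiv)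
Reagents that add atoms: none
Why: Divalent palladium forms the C3 enolate of ketone 4 and β-hydride elimination of a C2–H gives chromone 10, O2 returning zerovalent palladium to the divalent state. Transmetalation from 9 then gives an aryl–palladium species that inserts syn into C2=C3 of ring C, the aryl group going to C2 (β-carbon of the vinylogous ester O1–C2=C3–C4=O) and palladium to C3; because this leaves C2–H anti to the metal, the palladium enolate epimerises through its oxygen-bound form before syn β-hydride elimination restores C2=C3 and gives 11. The closest known reaction type is exactly this one-pot dehydrogenation/oxidative boron-Heck arylation of chroman-4-ones with aryl pinacol boronates. No ring is closed and no stereocentre is created. The step needs the aryl–palladium species to choose C2=C3 over the two other alkenes and the phenol to stay masked: the prenyl alkene is trisubstituted and unactivated, the chromene alkene of 9 is shielded by its quaternary neighbour and offers neither a syn β-hydrogen nor an enolate path after insertion, and the O7 acetate blocks Wacker-type closure onto the prenyl group. After the oxygen is purged, K2CO3 in MeOH transesterifies the activated aryl acetate of 11 and frees the 7-OH without any acid.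

Compound list
1 | 7-hydroxychroman-4-one | O=C1CCOc2cc(O)ccc21 | starting material
2 | 2-methylbut-3-en-2-ol | C=CC(C)(C)O | starting material
3 | 7-hydroxy-6-(3-methylbut-2-en-1-yl)chroman-4-one | CC(C)=CCc1cc2c(cc1O)OCCC2=O | intermediate
4 | 6-(3-methylbut-2-en-1-yl)-4-oxochroman-7-yl acetate | CC(C)=CCc1cc2c(cc1OC(C)=O)OCCC2=O | intermediate
5 | 4-bromophenol | Oc1ccc(Br)cc1 | starting material
6 | 3-methylbut-2-enal | CC(C)=CC=O | starting material
7 | (6Z)-4-bromo-6-(3-methylbut-2-en-1-ylidene)cyclohexa-2,4-dien-1-one (o-quinone methide, not isolated) | O=C1C=CC(Br)=C/C1=C/C=C(C)C | intermediate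
8 | 6-bromo-2,2-dimethyl-2H-chromene | CC1(C)C=Cc2cc(Br)ccc2O1 | intermediate
9 | 2-(2,2-dimethyl-2H-chromen-6-yl)-4,4,5,5-tetramethyl-1,3,2-dioxaborolane | CC1(C)C=Cc2cc(B3OC(C)(C)C(C)(C)O3)ccc2O1 | intermediate
10 | 6-(3-methylbut-2-en-1-yl)-4-oxo-4H-chromen-7-yl acetate (chromone acetate, not isolated) | CC(C)=CCc1cc2c(=O)ccoc2cc1OC(C)=O | intermediate
11 | 2-(2,2-dimethyl-2H-chromen-6-yl)-6-(3-methylbut-2-en-1-yl)-4-oxo-4H-chromen-7-yl acetate (kanzonol E acetate, not isolated) | CC(C)=CCc1cc2c(=O)cc(-c3ccc4c(c3)C=CC(C)(C)O4)oc2cc1OC(C)=O | intermediate
12 | kanzonol E, 2-(2,2-dimethyl-2H-chromen-6-yl)-7-hydroxy-6-(3-methylbut-2-en-1-yl)-4H-chromen-4-one | CC(C)=CCc1cc2c(=O)cc(-c3ccc4c(c3)C=CC(C)(C)O4)oc2cc1O | target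

Total step count: 5. Longest linear sequence: 3 steps (1, 2, 5 or 3, 4, 5).

Steps most likely to fail

Step 5. Several processes could erode the coupling:
- allylic C–H oxidation of the prenyl group at 100 °C;
- insertion of the aryl–palladium species into the wrong alkene;
- protodeboronation or oxidation of the boronate;
- premature loss of the acetate followed by oxidative cyclisation of the freed phenol.

The fallback separates bond formation from oxidation. It sets out from 4, which is dehydrogenated without metal by 2-iodoxybenzoic acid in DMSO at 65 °C to chromone acetate 10, now isolated. A redox-neutral Hayashi–Miyaura 1,4-addition of 9 ([Rh(OH)(cod)]2, dioxane–water, 50 °C) then forms the same C2–C1' bond. It gives racemic 2-(2,2-dimethyl-2H-chromen-6-yl)-6-(3-methylbut-2-en-1-yl)-4-oxochroman-7-yl acetate F1. A second dehydrogenation with 2-iodoxybenzoic acid in DMSO at 80 °C removes the transient C2 stereocentre and comes back to the route at 11, which is then methanolysed as a separate operation.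

Step 1. The cationic prenylation may suffer from poor discrimination between C6 and C8, from double alkylation and from acid-catalysed cyclisation of the ortho-prenylphenol to a chroman. The fallback replaces it by halogenation and cross-coupling. It sets out from 1, which is brominated with N-bromosuccinimide in MeCN at 0 °C at the less hindered position, giving 6-bromo-7-hydroxychroman-4-one F2. Acetylation (Ac2O, pyridine) gives 6-bromo-4-oxochroman-7-yl acetate F3. A Stille coupling with tributyl(3-methylbut-2-en-1-yl)stannane (Pd(PPh3)4, DMF, 90 °C) then fixes the prenyl group at C6 and comes back to the route at 4.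

Step 3. The templated ortho-hydroxyalkylation may be sluggish on a halogen-deactivated phenol, and the enal may self-condense on long heating. The fallback builds the pyran ring by a sigmatropic route. It sets out from 5, which is O-alkylated with 3-chloro-3-methylbut-1-yne (K2CO3, catalytic KI, acetone, reflux) to 1-bromo-4-[(2-methylbut-3-yn-2-yl)oxy]benzene F4. Heating in N,N-diethylaniline at 190 °C triggers the aromatic propargyl Claisen rearrangement, a 1,5-hydrogen shift and oxa-6π electrocyclisation, and comes back to the route at 8.

Further compounds
F1 | step 5 | racemic 2-(2,2-dimethyl-2H-chromen-6-yl)-6-(3-methylbut-2-en-1-yl)-4-oxochroman-7-yl acetate | CC(C)=CCc1cc2c(cc1OC(C)=O)OC(c1ccc3c(c1)C=CC(C)(C)O3)CC2=O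
F2 | step 1 | 6-bromo-7-hydroxychroman-4-one | O=C1CCOc2cc(O)c(Br)cc21
F3 | step 1 | 6-bromo-4-oxochroman-7-yl acetate | CC(=O)Oc1cc2c(cc1Br)C(=O)CCO2
F4 | step 3 | 1-bromo-4-[(2-methylbut-3-yn-2-yl)oxy]benzene | C#CC(C)(C)Oc1ccc(Br)cc1
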